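**Retrosynthetic overview**
1. Target 18 ⇒ ester C–O bond ⇒ (+)-phomalactone 9 + dienoic acid 17.
2. 9 ⇒ lactol 7 by a redox-neutral isomerisation (lactol → lactone, ketone → cis-carbinol). This is the proposed new Ru-catalysed step and it sets C5.
3. 7 ⇒ furyl carbinol 5 by Achmatowicz oxidative ring expansion (furan → pyranone). This is the key step and forms the only ring of the target. 5 ⇒ furfural 1 + propyne 2 by catalytic asymmetric alkenylation, which sets C6.
4. 17 ⇒ enal 14 + malonic acid 15 (Doebner); 14 ⇒ (S)-2-methyloctan-1-ol 12 (oxidation/Wittig); 12 ⇒ (R)-bromo alcohol 10 + pentylmagnesium bromide 11 (Cu-catalysed coupling; the chiral pool supplies the side-chain stereocentre).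

Target stereochemistry as read from the SMILES: lactone 5S,6S (cis), side chain 2E,4E,6S, propenyl E.

Assumption: dicyclohexylborane and the 16-electron Ru amido complex are used as preformed reagents, and 11 is used as its commercial ether solution.

**Step 1**
Reactants: 1 furfural (furan-2-carbaldehyde); 2 propyne
Product: 5 (S,E)-1-(furan-2-yl)but-2-en-1-ol, via (E)-dicyclohexyl(prop-1-enyl)borane 3 (not isolated), via (E)-methyl(prop-1-enyl)zinc 4 (not isolated)
Conditions: 2, Cy2BH, toluene, 0 °C → rt; Me2Zn, −78 °C; (−)-MIB (4 mol%), 1, −10 °C; H2O quench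
Reagents that add atoms: none
Why: syn-hydroboration gives the E-alkenylborane, and B→Zn transmetalation followed by amino-alcohol-catalysed asymmetric 1,2-addition of the alkenylzinc to the Si face of the aldehyde (Oppolzer/Walsh alkenylation) sets the S carbinol centre that becomes C6.

**Step 2**
Reactants: 5 (S,E)-1-(furan-2-yl)but-2-en-1-ol
Product: 7 (2S)-6-hydroxy-2-[(E)-prop-1-enyl]-2H-pyran-3(6H)-one (anomer mixture), via (S,2Z,6E)-5-hydroxy-4-oxoocta-2,6-dienal 6 (not isolated)
Conditions: NBS (1.05 equiv), NaHCO3, NaOAc, THF/H2O (4:1), 0 °C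
Reagents that add atoms: water (O)
Why: Achmatowicz rearrangement, an oxidative ring expansion in which bromonium-triggered hydration opens the electron-rich furan (far more nucleophilic than the propenyl alkene) to the Z-ene-dione, which recloses through the carbinol oxygen to the six-membered pyranone; the carbinol centre is untouched under the buffered conditions.

**Step 3**
Reactants: 7 (2S)-6-hydroxy-2-[(E)-prop-1-enyl]-2H-pyran-3(6H)-one
Product: 9 (+)-phomalactone [(5S,6S)-5-hydroxy-6-[(E)-prop-1-enyl]-5,6-dihydro-2H-pyran-2-one], via (S)-6-[(E)-prop-1-enyl]-2H-pyran-2,5(6H)-dione 8 (not isolated)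
Conditions: Ru(p-cymene)[(R,R)-TsDPEN] 16 e amido complex (2 mol%), CH2Cl2, 0 °C → rt, no added H-donor, acceptor or base
Reagents that add atoms: none
Why: Proposed new method: a redox-neutral, 1,2-selective hydrogen relocation from the hemiacetal C–H to the ketone C=O by a Noyori–Ikariya bifunctional catalyst; the Ru amide dehydrogenates the equilibrating lactol anomers through the outer-sphere Ru/N–H transition state to give ene-dione lactone 8 and Ru–H/N–H, which returns H−/H+ to the very electrophilic C5 ketone in a concerted six-membered transition state (a concerted 1,4-delivery to the ring-locked s-trans enone is geometrically impossible, so the C3=C4 bond should survive) from the face anti to the C6 propenyl group, giving the 5,6-cis (5S) alcohol, with the (R,R)-ligand as the predicted matched enantiomer (ring vinyl group in the "aryl" position) and lactone formation making the isomerisation downhill; closest known chemistry is the Ir-catalysed internal redox isomerisation of Achmatowicz lactols (which instead moves hydrogen to the C=C bond and gives saturated keto-lactones), Ru/Ir-amide dehydrogenation of lactols to lactones, and C=O-selective Ru–TsDPEN transfer hydrogenation of conjugated ynones.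

**Step 4**
Reactants: 10 (R)-3-bromo-2-methylpropan-1-ol; 11 pentylmagnesium bromide
Product: 12 (S)-2-methyloctan-1-ol
Conditions: 11 (3 equiv), Li2CuCl4 (5 mol%), THF, −78 → 0 °C; aq NH4Cl
Reagents that add atoms: none
Why: Kochi-type Cu-catalysed sp3–sp3 cross-coupling of the primary bromide with the Grignard reagent (the first equivalent only deprotonates the OH); the stereocentre is not involved, and the descriptor changes from R to S only because the CIP priorities change.

**Step 5**
Reactants: 12 (S)-2-methyloctan-1-ol
Product: 14 (S,E)-2,4-dimethyldec-2-enal, via (S)-2-methyloctanal 13 (not isolated)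
Conditions: TEMPO (10 mol%), PhI(OAc)2 (1.1 equiv), CH2Cl2, rt; NaHCO3 wash, solvent swap; Ph3P=C(Me)CHO (1.3 equiv), toluene, 80 °C
Reagents that add atoms: 2-(triphenylphosphoranylidene)propanal, CC(C=O)=P(c1ccccc1)(c1ccccc1)c1ccccc1
Why: TEMPO/BAIB oxidation is non-epimerising, and the crude α-methyl aldehyde is taken straight into a Wittig olefination with the stabilised formyl ylide, which gives the E-trisubstituted enal without touching the stereocentre.

**Step 6**
Reactants: 14 (S,E)-2,4-dimethyldec-2-enal; 15 malonic acid
Product: 17 (2E,4E,6S)-4,6-dimethyldodeca-2,4-dienoic acid, via 2-[(2E,4S)-2,4-dimethyldec-2-enylidene]malonic acid 16 (not isolated)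
Conditions: 15 (2 equiv), pyridine (no secondary amine), 70 → 90 °C; aq HCl
Reagents that add atoms: none
Why: Knoevenagel–Doebner condensation, in which decarboxylation of the alkylidene malonic acid in pyridine gives the E-acrylic acid directly while the existing E-trisubstituted alkene and the stereocentre are carried through.

**Step 7**
Reactants: 9 (+)-phomalactone; 17 (2E,4E,6S)-4,6-dimethyldodeca-2,4-dienoic acid
Product: 18 (2S,3S)-6-oxo-2-[(E)-prop-1-enyl]-3,6-dihydro-2H-pyran-3-yl (2E,4E,6S)-4,6-dimethyldodeca-2,4-dienoate (target)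
Conditions: DCC (1.2 equiv), DMAP (10 mol%), CH2Cl2, 0 °C → rt
Reagents that add atoms: none
Why: Steglich esterification acylates the C5 hydroxyl without breaking its C–O bond (retention), and because 17 is enantiopure any minor enantiomer of 9 ends up as a chromatographically separable diastereomer.

**Compound list**
1 | furfural (furan-2-carbaldehyde) | O=Cc1ccco1 | starting material
2 | propyne | CC#C | starting material
3 | (E)-dicyclohexyl(prop-1-enyl)borane | C/C=C/B(C1CCCCC1)C1CCCCC1 | intermediate (not isolated)
4 | (E)-methyl(prop-1-enyl)zinc | C/C=C/[Zn]C | intermediate (not isolated)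
5 | (S,E)-1-(furan-2-yl)but-2-en-1-ol | C/C=C/[C@H](O)c1ccco1 | intermediate
6 | (S,2Z,6E)-5-hydroxy-4-oxoocta-2,6-dienal | C/C=C/[C@H](O)C(=O)/C=C\C=O | intermediate (not isolated)
7 | (2S)-6-hydroxy-2-[(E)-prop-1-enyl]-2H-pyran-3(6H)-one (both anomers) | C/C=C/[C@@H]1OC(O)C=CC1=O | intermediate
8 | (S)-6-[(E)-prop-1-enyl]-2H-pyran-2,5(6H)-dione | C/C=C/[C@@H]1OC(=O)C=CC1=O | intermediate (not isolated)
9 | (+)-phomalactone, (5S,6S)-5-hydroxy-6-[(E)-prop-1-enyl]-5,6-dihydro-2H-pyran-2-one | C/C=C/[C@@H]1OC(=O)C=C[C@@H]1O | intermediate
10 | (R)-3-bromo-2-methylpropan-1-ol | C[C@H](CO)CBr | starting material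
11 | pentylmagnesium bromide | CCCCC[Mg]Br | starting material
12 | (S)-2-methyloctan-1-ol | C[C@H](CO)CCCCCC | intermediate
13 | (S)-2-methyloctanal | C[C@H](C=O)CCCCCC | intermediate (not isolated)
14 | (S,E)-2,4-dimethyldec-2-enal | O=C/C(C)=C/[C@@H](C)CCCCCC | intermediate
15 | malonic acid | OC(=O)CC(=O)O | starting material
16 | 2-[(2E,4S)-2,4-dimethyldec-2-enylidene]malonic acid | OC(=O)C(C(=O)O)=C/C(C)=C/[C@@H](C)CCCCCC | intermediate (not isolated)
17 | (2E,4E,6S)-4,6-dimethyldodeca-2,4-dienoic acid | OC(=O)/C=C/C(C)=C/[C@@H](C)CCCCCC | intermediate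
18 | (2S,3S)-6-oxo-2-[(E)-prop-1-enyl]-3,6-dihydro-2H-pyran-3-yl (2E,4E,6S)-4,6-dimethyldodeca-2,4-dienoate | C/C=C/[C@@H]1OC(=O)C=C[C@@H]1OC(=O)/C=C/C(C)=C/[C@@H](C)CCCCCC | target

**Count**
Total steps: 7. Longest linear sequence: 4 (steps 1 → 2 → 3 → 7, or 4 → 5 → 6 → 7).

**Steps most likely to fail**

Step 3 (the proposed new isomerisation). The risks are 1,4-hydride delivery (saturated keto-lactone), C6 epimerisation of transient 8, reversible re-oxidation of 9, and catalyst inhibition by acidic residues from step 2. The fallback sets out from 7 and returns at 9 using known chemistry. The lactol 7 is oxidised with Jones reagent in acetone at 0 °C to the keto-lactone 8, which is now isolated. 8 is then reduced under Luche conditions (NaBH4, CeCl3·7H2O, MeOH/CH2Cl2, −78 °C), where hydride attacks anti to the propenyl group and gives the cis alcohol 9. This costs one extra step and makes no compound outside the list.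

Step 1 (asymmetric alkenylation). The risks are handling a gaseous alkyne and eroded ee from background addition to the coordinating heteroaryl aldehyde. The fallback sets out from 1 and returns at 5. Addition of 1-propynylmagnesium bromide in THF at 0 °C gives rac-1-(furan-2-yl)but-2-yn-1-ol F1. Sharpless kinetic resolution (Ti(OiPr)4, D-(−)-DIPT, TBHP 0.6 equiv, 4 Å MS, CH2Cl2, −20 °C) leaves the slow-reacting (S)-1-(furan-2-yl)but-2-yn-1-ol F2 in high ee. The fast enantiomer is consumed as (2R)-6-hydroxy-2-(prop-1-yn-1-yl)-2H-pyran-3(6H)-one F3 and removed by chromatography; the alkyne is inert to the epoxidation reagent. Trans-selective reduction of F2 with Red-Al in THF at 0 °C then gives 5.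

Step 6 (Doebner condensation). The risks are sluggish condensation at the α-branched enal and, in hot pyridine, bis-vinylogous deprotonation of 16 at the stereocentre (loss of ee or double-bond migration). The fallback sets out from 14 and returns at 17. Horner–Wadsworth–Emmons olefination with triethyl phosphonoacetate (NaH, THF, 0 °C) gives ethyl (2E,4E,6S)-4,6-dimethyldodeca-2,4-dienoate F4. Saponification with LiOH in THF/MeOH/H2O at rt then gives 17.

**Further compounds**
F1 | step 1 | rac-1-(furan-2-yl)but-2-yn-1-ol | CC#CC(O)c1ccco1
F2 | step 1 | (S)-1-(furan-2-yl)but-2-yn-1-ol | CC#C[C@H](O)c1ccco1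
F3 | step 1 | (2R)-6-hydroxy-2-(prop-1-yn-1-yl)-2H-pyran-3(6H)-one | CC#C[C@H]1OC(O)C=CC1=O
F0 | step 3 | none | none
F4 | step 6 | ethyl (2E,4E,6S)-4,6-dimethyldodeca-2,4-dienoate | CCOC(=O)/C=C/C(C)=C/[C@@H](C)CCCCCC
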